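**Retrosynthetic overview**
1. The target is epirobinetinidol-(4β→8)-epirobinetinidol-(4α→8)-epicatechin, 2,3-cis in all three units. It is reached by hydrogenolysis of a pentadeca-O-benzyl ether. The middle C4–terminal C8 bond comes from an 8-lithio flavan and a C4 ketone, then hydride delivery to the C4 cation (3,4-cis). The upper C4–middle C8 bond comes from a flavan-4-yl cation and C8 of a 5,7-dioxygenated flavan (3,4-trans).
2. The upper and middle units both come from (−)-epigallocatechin. Their 5-oxygen is deleted through the C4 ketone (peri-directed debenzylation, triflation, Pd/silane reduction). For the middle unit this is done only after the coupling, so that its A ring is still a phloroglucinol-type C8 nucleophile.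
3. The terminal unit is made de novo. Its C ring (O1–C2–C3–C4–C4a–C8a) is not closed directly: a 2-aryl-3-hydroxy-3-(mesyloxymethyl)-2,3-dihydrobenzofuran is ring-expanded by a 1,2-aryl shift to the flavan-3-one. Transfer hydrogenation with dynamic kinetic resolution then sets C2 and C3.
4. Enabling feature: the A ring of the terminal unit is a phloroglucinol ring. Its carbon C4a (C3a of the benzofuran) has the O1-bearing C8a and the O-bearing C5 as ortho neighbours and the O-bearing C7 in the para position. This makes it an exceptionally good migrating group from C3 to the exocyclic CH2 (the future C4), while the oxygen on C3 becomes the carbonyl that makes the shift irreversible.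
5. Ring order: dihydrobenzofuran ring (step 2) → terminal C ring (step 5). The C rings of the upper and middle units come from the chiral pool; no ring is formed after step 5.

Key step: step 5

Remark: read from the SMILES, the units are (2R,3R,4R) upper, (2R,3R,4S) middle and (2R,3R) terminal (epirobinetinidol = (2R,3R)-3,7,3',4',5'-pentahydroxyflavan); racemic compounds 3–11 are drawn without stereodescriptors because the benzofuran C3 is erased in step 5 and C2 is set in step 6; the sense of induction in step 6 is assumed, and the mirror-image Ru catalyst is to be used if it proves opposite.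

**Route**

Step 1
Reactants: 1 3,4-bis(benzyloxy)benzaldehyde; 2 methyl dichloroacetate
Product: 4 methyl 3-[3,4-bis(benzyloxy)phenyl]-3-chloro-2-oxopropanoate (racemic), via chloroglycidic ester 3 (not isolated)
Conditions: NaOMe, Et2O, 0 → 20 °C
Reagents that add atoms: none
Why: Darzens condensation gives the α-chloroglycidic ester 3, whose benzylic C–O bond opens under the push of the electron-rich aryl group with a 1,2-chloride shift to the β-chloro-α-keto ester; the new stereocentre is racemic, which suffices because it becomes the epimerisable C2 of ketone 11.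

Step 2
Reactants: 4 methyl 3-[3,4-bis(benzyloxy)phenyl]-3-chloro-2-oxopropanoate; 5 3,5-bis(benzyloxy)phenol
Product: 7 methyl 4,6-bis(benzyloxy)-2-[3,4-bis(benzyloxy)phenyl]-3-hydroxy-2,3-dihydro-1-benzofuran-3-carboxylate (racemic; both diastereomers), via aryloxy keto ester 6 (not isolated)
Conditions: K2CO3, acetone, 0 → 20 °C; filter; then Sc(OTf)3 (10 mol %), CH2Cl2, 0 °C
Reagents that add atoms: none
Why: Williamson O-alkylation of the phenoxide at the activated benzylic α-keto chloride is followed by Lewis-acid-catalysed intramolecular Friedel–Crafts hydroxyalkylation of the α-keto ester (5-exo-trig; an interrupted Feist–Bénary-type annulation) at a ring carbon ortho to the ether oxygen (both ortho carbons are equivalent); C2 and C3 form as a racemic diastereomer mixture, which is harmless because C3 is erased in step 5 and C2 is reset in step 6.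

Step 3
Reactants: 7 hydroxy ester
Product: 8 4,6-bis(benzyloxy)-2-[3,4-bis(benzyloxy)phenyl]-3-(hydroxymethyl)-2,3-dihydro-1-benzofuran-3-ol (racemic; both diastereomers)
Conditions: LiAlH4, THF, 0 °C
Reagents that add atoms: none
Why: LiAlH4 reduction of the α-hydroxy ester to the primary alcohol; the tertiary alcohol, the benzyl ethers and both stereocentres are untouched.

Step 4
Reactants: 8 diol
Product: 9 [4,6-bis(benzyloxy)-2-[3,4-bis(benzyloxy)phenyl]-3-hydroxy-2,3-dihydro-1-benzofuran-3-yl]methyl methanesulfonate (racemic; both diastereomers; used crude)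
Conditions: MsCl, Et3N, CH2Cl2, −40 °C
Reagents that add atoms: methanesulfonyl chloride CS(=O)(=O)Cl
Why: Chemoselective sulfonylation of the primary hydroxyl in the presence of the tertiary one puts the leaving group on the carbon that becomes C4; no stereocentre is affected.

Step 5
Reactants: 9 hydroxy mesylate
Product: 11 5,7-bis(benzyloxy)-2-[3,4-bis(benzyloxy)phenyl]chroman-3-one (racemic), via diethylaluminium alkoxide 10 (not isolated)
Conditions: Et3Al (2.5 equiv), CH2Cl2, −78 → −20 °C
Reagents that add atoms: none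
Why: Et3Al turns the tertiary hydroxyl into the diethylaluminium alkoxide 10 and, as a Lewis acid, loosens the primary mesylate; the arene carbon C3a then attacks the CH2 carbon from the rear (3-exo-tet, phenonium-like bridged transition state) while the lone pair of the C3–O(Al) oxygen expels C3a from C3, so the aryl group ends on the former CH2 carbon and C3 becomes the carbonyl carbon. The closest known reaction type is the Tiffeneau–Demjanov and organoaluminium-promoted semipinacol ring expansion of 1-(aminomethyl)- or 1-(sulfonyloxymethyl)indan-1-ols to 2-tetralones by aryl migration. The five-membered ring O1–C2–C3–C3a–C7a is thereby enlarged to the six-membered ring O1–C2–C3–C4–C4a–C8a by a 1,2-shift (ring expansion, not a new cyclisation). No stereocentre is created: the carbinol centre becomes sp2, so both diastereomers of 9 converge on one ketone, and C2 is left for step 6. The selectivity needed is migration of the aryl carbon in preference to C2 (which would give the flavan-4-one) and in preference to epoxide closure or dehydration to the benzofuran; it is secured by the 2,4,6-trioxygenated migrating ring (ipso carbon flanked by the O1-bearing carbon and the 4-benzyloxy carbon, para to the 6-benzyloxy carbon) and by the Lewis-acidic, non-basic and aprotic medium.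

Step 6
Reactants: 11 racemic flavan-3-one
Product: 12 (2R,3R)-5,7-bis(benzyloxy)-2-[3,4-bis(benzyloxy)phenyl]chroman-3-ol (5,7,3',4'-tetra-O-benzyl-(−)-epicatechin)
Conditions: RuCl[(R,R)-TsDPEN](p-cymene) (2 mol %), HCO2H/Et3N (5:2), CH2Cl2, 25 °C, argon
Reagents that add atoms: none
Why: Noyori–Ikariya asymmetric transfer hydrogenation with dynamic kinetic resolution: C2 (α to the carbonyl; benzylic; O-substituted) epimerises through the enol in the HCO2H/Et3N medium while the catalyst reduces the (2R) ketone faster and delivers hydride anti to the 2-aryl group, so that C2 (R) and the cis C3 (R) are set together, as for other α-aryl cyclic ketones.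

Step 7
Reactants: 12 tetra-O-benzylepicatechin
Product: 13 (2R,3R)-5,7-bis(benzyloxy)-2-[3,4-bis(benzyloxy)phenyl]-8-bromochroman-3-ol
Conditions: NBS, CH2Cl2, −20 → 20 °C
Reagents that add atoms: N-bromosuccinimide O=C1CCC(=O)N1Br
Why: Electrophilic aromatic bromination of the phloroglucinol-type A ring at C8, the free position next to O1 that is less hindered than C6 between two benzyloxy groups (the regioselectivity established for tetra-O-benzyl catechins); stereocentres unaffected.

Step 8
Reactants: 13 8-bromo alcohol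
Product: 14 (2R,3R)-3,5,7-tris(benzyloxy)-2-[3,4-bis(benzyloxy)phenyl]-8-bromochroman
Conditions: NaH, BnBr, DMF, 0 → 20 °C
Reagents that add atoms: benzyl bromide BrCc1ccccc1
Why: Williamson etherification of the secondary alkoxide protects the 3-OH before the lithiation; stereocentres unaffected.

Step 9
Reactants: 15 (−)-epigallocatechin
Product: 17 3,5,7,3',4',5'-hexa-O-benzyl-(−)-epigallocatechin, via penta-O-benzyl ether 16 (not isolated)
Conditions: BnBr, K2CO3, DMF, 0 → 20 °C; then NaH, 0 °C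
Reagents that add atoms: benzyl bromide BrCc1ccccc1
Why: Williamson O-benzylation of the five phenols with the mild base (which avoids the C2 epimerisation that free catechins suffer with strong base) and then of the 3-alkoxide with NaH; C2 and C3 (2R,3R; cis) come unchanged from the chiral pool.

Step 10
Reactants: 17 hexa-O-benzylepigallocatechin
Product: 18 (2R,3R,4S)-3,5,7-tris(benzyloxy)-2-[3,4,5-tris(benzyloxy)phenyl]chroman-4-ol (4β-OH)
Conditions: DDQ, CH2Cl2/H2O, 20 °C
Reagents that add atoms: water O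
Why: DDQ abstracts hydride from the benzylic C4–H to give the A-ring-stabilised C4 cation, which water captures anti to the 3-benzyloxy and 2-aryl groups (4β-OH), the usual C4 functionalisation of benzylated catechins.

Step 11
Reactants: 18 4β-alcohol
Product: 19 (2R,3S)-3,5,7-tris(benzyloxy)-2-[3,4,5-tris(benzyloxy)phenyl]chroman-4-one
Conditions: Dess–Martin periodinane, NaHCO3, CH2Cl2, 20 °C
Reagents that add atoms: none
Why: Dess–Martin oxidation of the benzylic alcohol to the aryl ketone under buffered conditions that do not epimerise C3.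

Step 12
Reactants: 19 ketone
Product: 20 (2R,3S)-3,7-bis(benzyloxy)-5-hydroxy-2-[3,4,5-tris(benzyloxy)phenyl]chroman-4-one
Conditions: MgBr2·OEt2, toluene/Et2O, 20 → 40 °C
Reagents that add atoms: none
Why: Chelation-controlled dealkylation: MgBr2 bound between the C4 carbonyl and the peri 5-oxygen (six-membered chelate) activates only this aryl benzyl ether for bromide attack at its benzylic carbon, the selective debenzylation ortho to a carbonyl group.

Step 13
Reactants: 20 5-hydroxy ketone
Product: 21 (2R,3S)-3,7-bis(benzyloxy)-4-oxo-2-[3,4,5-tris(benzyloxy)phenyl]chroman-5-yl trifluoromethanesulfonate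
Conditions: Tf2O, pyridine, CH2Cl2, 0 °C
Reagents that add atoms: trifluoromethanesulfonic anhydride O=S(=O)(OS(=O)(=O)C(F)(F)F)C(F)(F)F
Why: Triflation of the hydrogen-bonded phenol turns the C5 oxygen into a leaving group for reductive removal.

Step 14
Reactants: 21 aryl triflate
Product: 22 (2R,3S)-3,7-bis(benzyloxy)-2-[3,4,5-tris(benzyloxy)phenyl]chroman-4-one
Conditions: Pd(OAc)2 (5 mol %), dppp, Et3SiH, DMF, 60 °C
Reagents that add atoms: none
Why: Pd-catalysed reduction of the aryl triflate with the silane as hydride source (oxidative addition, hydride transfer from silicon, reductive elimination) under neutral conditions that spare the benzyl ethers and the epimerisable C3 next to the ketone.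

Step 15
Reactants: 22 5-deoxy ketone
Product: 23 (2R,3R,4R)-3,7-bis(benzyloxy)-2-[3,4,5-tris(benzyloxy)phenyl]chroman-4-ol (4α-OH expected)
Conditions: NaBH4, THF/MeOH, −20 °C
Reagents that add atoms: none
Why: NaBH4 reduction with hydride entering anti to the 3-benzyloxy and 2-aryl groups (4α-alcohol expected); the C4 configuration is immaterial because C4 is ionised in step 16.

Step 16
Reactants: 23 flavan-4-ol; 17 hexa-O-benzylepigallocatechin (3 equiv)
Product: 24 3,7,3',4',5'-penta-O-benzyl-epirobinetinidol-(4β→8)-3,5,7,3',4',5'-hexa-O-benzyl-epigallocatechin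
Conditions: BF3·OEt2 (1.5 equiv), CH2Cl2, −40 → 0 °C
Reagents that add atoms: none
Why: BF3-mediated ionisation gives the flavan-4-yl cation (stabilised by O1 and the 7-benzyloxy group), which C8 of the phloroglucinol ring of 17 attacks in a Friedel–Crafts reaction from the β face anti to the 3-benzyloxy and 2-aryl groups, setting the 4β→8 bond (3,4-trans; 4R); the resorcinol-type A ring of 23 is far less nucleophilic than 17, which suppresses self-condensation.

Step 17
Reactants: 24 protected dimer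
Product: 25 penta-O-benzyl-epirobinetinidol-(4β→8)-hexa-O-benzyl-4β-hydroxy-epigallocatechin
Conditions: DDQ, CH2Cl2/H2O, 20 °C
Reagents that add atoms: water O
Why: DDQ oxidation as in step 10 at the only CH2 group benzylic to a trioxygenated ring (C4 of the lower unit), with water adding anti to the 3-benzyloxy group; this stereocentre is removed again in step 18.

Step 18
Reactants: 25 dimer 4-alcohol
Product: 26 penta-O-benzyl-epirobinetinidol-(4β→8)-hexa-O-benzyl-4-oxo-epigallocatechin
Conditions: Dess–Martin periodinane, NaHCO3, CH2Cl2, 20 °C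
Reagents that add atoms: none
Why: Dess–Martin oxidation to the lower-unit C4 ketone, which serves as the handle for the C5 deoxygenation and as the electrophile of step 22.

Step 19
Reactants: 26 dimer ketone
Product: 27 penta-O-benzyl-epirobinetinidol-(4β→8)-3,7,3',4',5'-penta-O-benzyl-4-oxo-epigallocatechin (free 5-OH)
Conditions: MgBr2·OEt2, toluene/Et2O, 20 → 40 °C
Reagents that add atoms: none
Why: Chelation-controlled debenzylation as in step 12; only the 5-benzyloxy group of the lower unit has a peri carbonyl group.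

Step 20
Reactants: 27 dimer 5-hydroxy ketone
Product: 28 5-O-triflate of 27
Conditions: Tf2O, pyridine, CH2Cl2, 0 °C
Reagents that add atoms: trifluoromethanesulfonic anhydride O=S(=O)(OS(=O)(=O)C(F)(F)F)C(F)(F)F
Why: Phenol triflation as in step 13.

Step 21
Reactants: 28 dimer triflate
Product: 29 penta-O-benzyl-epirobinetinidol-(4β→8)-3,7,3',4',5'-penta-O-benzyl-4-oxo-epirobinetinidol
Conditions: Pd(OAc)2 (5 mol %), dppp, Et3SiH, DMF, 60 °C
Reagents that add atoms: none
Why: Pd/silane reduction of the aryl triflate as in step 14, now giving the 5-deoxy middle unit without touching C3 next to the ketone.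

Step 22
Reactants: 14 8-bromo-penta-O-benzylepicatechin; 29 dimer ketone
Product: 31 protected trimer carbinol (middle unit C4: OH α and terminal aryl β), via aryllithium 30 (not isolated)
Conditions: 14, t-BuLi (2.1 equiv), THF, −78 °C; then 29, −78 → 0 °C
Reagents that add atoms: none
Why: Bromine–lithium exchange gives the C8 aryllithium, which undergoes 1,2-addition to the C4 ketone from the β face anti to the 3-benzyloxy and 2-aryl groups (the established way to join an 8-lithio flavan to a flavan-4-one); the configuration of the carbinol carbon is immaterial because it is ionised in step 23.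

Step 23
Reactants: 31 trimer carbinol
Product: 32 pentadeca-O-benzyl-epirobinetinidol-(4β→8)-epirobinetinidol-(4α→8)-epicatechin
Conditions: Bu3SnH, CF3CO2H, CH2Cl2, 0 °C
Reagents that add atoms: none
Why: Ionic hydrogenation: the acid ionises the tertiary diaryl carbinol to the planar C4 cation and Bu3SnH delivers hydride from the β face anti to the 3-benzyloxy and 2-aryl groups, which places the terminal aryl group α and sets the all-cis (2R,3R,4S) middle unit.

Step 24
Reactants: 32 perbenzylated trimer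
Product: 33 epirobinetinidol-(4β→8)-epirobinetinidol-(4α→8)-epicatechin (CNP0115797.2)
Conditions: H2 (1 atm), Pd(OH)2/C, THF/MeOH/H2O, 20 °C
Reagents that add atoms: none
Why: Hydrogenolysis of all fifteen benzyl ethers under neutral conditions that leave the interflavan bonds and all eight stereocentres untouched.

**Compound list**
1 | 3,4-bis(benzyloxy)benzaldehyde | O=Cc1ccc(OCc2ccccc2)c(OCc2ccccc2)c1 | starting material
2 | methyl dichloroacetate | COC(=O)C(Cl)Cl | starting material
3 | methyl 3-[3,4-bis(benzyloxy)phenyl]-2-chlorooxirane-2-carboxylate (racemic) | COC(=O)C1(Cl)OC1c1ccc(OCc2ccccc2)c(OCc2ccccc2)c1 | intermediate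
4 | methyl 3-[3,4-bis(benzyloxy)phenyl]-3-chloro-2-oxopropanoate (racemic) | COC(=O)C(=O)C(Cl)c1ccc(OCc2ccccc2)c(OCc2ccccc2)c1 | intermediate
5 | 3,5-bis(benzyloxy)phenol | Oc1cc(OCc2ccccc2)cc(OCc2ccccc2)c1 | starting material
6 | methyl 3-[3,5-bis(benzyloxy)phenoxy]-3-[3,4-bis(benzyloxy)phenyl]-2-oxopropanoate (racemic) | COC(=O)C(=O)C(Oc1cc(OCc2ccccc2)cc(OCc2ccccc2)c1)c1ccc(OCc2ccccc2)c(OCc2ccccc2)c1 | intermediate
7 | methyl 4,6-bis(benzyloxy)-2-[3,4-bis(benzyloxy)phenyl]-3-hydroxy-2,3-dihydro-1-benzofuran-3-carboxylate (racemic; both C2/C3 diastereomers) | COC(=O)C1(O)C(c2ccc(OCc3ccccc3)c(OCc3ccccc3)c2)Oc2cc(OCc3ccccc3)cc(OCc3ccccc3)c21 | intermediate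
8 | 4,6-bis(benzyloxy)-2-[3,4-bis(benzyloxy)phenyl]-3-(hydroxymethyl)-2,3-dihydro-1-benzofuran-3-ol (racemic; both diastereomers) | OCC1(O)C(c2ccc(OCc3ccccc3)c(OCc3ccccc3)c2)Oc2cc(OCc3ccccc3)cc(OCc3ccccc3)c21 | intermediate
9 | [4,6-bis(benzyloxy)-2-[3,4-bis(benzyloxy)phenyl]-3-hydroxy-2,3-dihydro-1-benzofuran-3-yl]methyl methanesulfonate (racemic; both diastereomers) | CS(=O)(=O)OCC1(O)C(c2ccc(OCc3ccccc3)c(OCc3ccccc3)c2)Oc2cc(OCc3ccccc3)cc(OCc3ccccc3)c21 | intermediate
10 | diethylaluminium alkoxide of 9 | CC[Al](CC)OC1(COS(C)(=O)=O)C(c2ccc(OCc3ccccc3)c(OCc3ccccc3)c2)Oc2cc(OCc3ccccc3)cc(OCc3ccccc3)c21 | intermediate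
11 | 5,7-bis(benzyloxy)-2-[3,4-bis(benzyloxy)phenyl]chroman-3-one (racemic) | O=C1Cc2c(OCc3ccccc3)cc(OCc3ccccc3)cc2OC1c1ccc(OCc2ccccc2)c(OCc2ccccc2)c1 | intermediate
12 | (2R,3R)-5,7-bis(benzyloxy)-2-[3,4-bis(benzyloxy)phenyl]chroman-3-ol (tetra-O-benzyl-(−)-epicatechin) | c1c(OCc3ccccc3)cc(OCc3ccccc3)c2c1O[C@H](c1ccc(OCc3ccccc3)c(OCc3ccccc3)c1)[C@H](O)C2 | intermediate
13 | (2R,3R)-5,7-bis(benzyloxy)-2-[3,4-bis(benzyloxy)phenyl]-8-bromochroman-3-ol | Brc1c(OCc3ccccc3)cc(OCc3ccccc3)c2c1O[C@H](c1ccc(OCc3ccccc3)c(OCc3ccccc3)c1)[C@H](O)C2 | intermediate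
14 | (2R,3R)-3,5,7-tris(benzyloxy)-2-[3,4-bis(benzyloxy)phenyl]-8-bromochroman | Brc1c(OCc3ccccc3)cc(OCc3ccccc3)c2c1O[C@H](c1ccc(OCc3ccccc3)c(OCc3ccccc3)c1)[C@H](OCc1ccccc1)C2 | intermediate
15 | (−)-epigallocatechin, (2R,3R)-2-(3,4,5-trihydroxyphenyl)chroman-3,5,7-triol | Oc1cc(O)c2c(c1)O[C@H](c1cc(O)c(O)c(O)c1)[C@H](O)C2 | starting material
16 | 5,7,3',4',5'-penta-O-benzyl-(−)-epigallocatechin | c1ccccc1COc1cc(OCc2ccccc2)c2c(c1)O[C@H](c1cc(OCc3ccccc3)c(OCc3ccccc3)c(OCc3ccccc3)c1)[C@H](O)C2 | intermediate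
17 | 3,5,7,3',4',5'-hexa-O-benzyl-(−)-epigallocatechin | c1ccccc1COc1cc(OCc2ccccc2)c2c(c1)O[C@H](c1cc(OCc3ccccc3)c(OCc3ccccc3)c(OCc3ccccc3)c1)[C@H](OCc1ccccc1)C2 | intermediate
18 | (2R,3R,4S)-3,5,7-tris(benzyloxy)-2-[3,4,5-tris(benzyloxy)phenyl]chroman-4-ol (4β-OH) | c1ccccc1COc1cc(OCc2ccccc2)c2c(c1)O[C@H](c1cc(OCc3ccccc3)c(OCc3ccccc3)c(OCc3ccccc3)c1)[C@H](OCc1ccccc1)[C@H]2O | intermediate
19 | (2R,3S)-3,5,7-tris(benzyloxy)-2-[3,4,5-tris(benzyloxy)phenyl]chroman-4-one | c1ccccc1COc1cc(OCc2ccccc2)c2c(c1)O[C@H](c1cc(OCc3ccccc3)c(OCc3ccccc3)c(OCc3ccccc3)c1)[C@H](OCc1ccccc1)C2=O | intermediate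
20 | (2R,3S)-3,7-bis(benzyloxy)-5-hydroxy-2-[3,4,5-tris(benzyloxy)phenyl]chroman-4-one | c1ccccc1COc1cc(O)c2c(c1)O[C@H](c1cc(OCc3ccccc3)c(OCc3ccccc3)c(OCc3ccccc3)c1)[C@H](OCc1ccccc1)C2=O | intermediate
21 | (2R,3S)-3,7-bis(benzyloxy)-4-oxo-2-[3,4,5-tris(benzyloxy)phenyl]chroman-5-yl trifluoromethanesulfonate | c1ccccc1COc1cc(OS(=O)(=O)C(F)(F)F)c2c(c1)O[C@H](c1cc(OCc3ccccc3)c(OCc3ccccc3)c(OCc3ccccc3)c1)[C@H](OCc1ccccc1)C2=O | intermediate
22 | (2R,3S)-3,7-bis(benzyloxy)-2-[3,4,5-tris(benzyloxy)phenyl]chroman-4-one | c1ccccc1COc1ccc2c(c1)O[C@H](c1cc(OCc3ccccc3)c(OCc3ccccc3)c(OCc3ccccc3)c1)[C@H](OCc1ccccc1)C2=O | intermediate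
23 | (2R,3R,4R)-3,7-bis(benzyloxy)-2-[3,4,5-tris(benzyloxy)phenyl]chroman-4-ol (4α-OH) | c1ccccc1COc1ccc2c(c1)O[C@H](c1cc(OCc3ccccc3)c(OCc3ccccc3)c(OCc3ccccc3)c1)[C@H](OCc1ccccc1)[C@@H]2O | intermediate
24 | 3,7,3',4',5'-penta-O-benzyl-epirobinetinidol-(4β→8)-3,5,7,3',4',5'-hexa-O-benzyl-epigallocatechin | c1ccccc1COc1ccc2c(c1)O[C@H](c1cc(OCc3ccccc3)c(OCc3ccccc3)c(OCc3ccccc3)c1)[C@H](OCc1ccccc1)[C@H]2c1c(OCc3ccccc3)cc(OCc3ccccc3)c2c1O[C@H](c1cc(OCc3ccccc3)c(OCc3ccccc3)c(OCc3ccccc3)c1)[C@H](OCc1ccccc1)C2 | intermediate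
25 | 24 with a 4β-hydroxyl on the lower unit | c1ccccc1COc1ccc2c(c1)O[C@H](c1cc(OCc3ccccc3)c(OCc3ccccc3)c(OCc3ccccc3)c1)[C@H](OCc1ccccc1)[C@H]2c1c(OCc3ccccc3)cc(OCc3ccccc3)c2c1O[C@H](c1cc(OCc3ccccc3)c(OCc3ccccc3)c(OCc3ccccc3)c1)[C@H](OCc1ccccc1)[C@H]2O | intermediate
26 | 24 with a C4 ketone in the lower unit | c1ccccc1COc1ccc2c(c1)O[C@H](c1cc(OCc3ccccc3)c(OCc3ccccc3)c(OCc3ccccc3)c1)[C@H](OCc1ccccc1)[C@H]2c1c(OCc3ccccc3)cc(OCc3ccccc3)c2c1O[C@H](c1cc(OCc3ccccc3)c(OCc3ccccc3)c(OCc3ccccc3)c1)[C@H](OCc1ccccc1)C2=O | intermediate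
27 | 26 with free 5-OH in the lower unit | c1ccccc1COc1ccc2c(c1)O[C@H](c1cc(OCc3ccccc3)c(OCc3ccccc3)c(OCc3ccccc3)c1)[C@H](OCc1ccccc1)[C@H]2c1c(OCc3ccccc3)cc(O)c2c1O[C@H](c1cc(OCc3ccccc3)c(OCc3ccccc3)c(OCc3ccccc3)c1)[C@H](OCc1ccccc1)C2=O | intermediate
28 | 5-O-triflate of 27 | c1ccccc1COc1ccc2c(c1)O[C@H](c1cc(OCc3ccccc3)c(OCc3ccccc3)c(OCc3ccccc3)c1)[C@H](OCc1ccccc1)[C@H]2c1c(OCc3ccccc3)cc(OS(=O)(=O)C(F)(F)F)c2c1O[C@H](c1cc(OCc3ccccc3)c(OCc3ccccc3)c(OCc3ccccc3)c1)[C@H](OCc1ccccc1)C2=O | intermediate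
29 | penta-O-benzyl-epirobinetinidol-(4β→8)-3,7,3',4',5'-penta-O-benzyl-4-oxo-epirobinetinidol | c1ccccc1COc1ccc2c(c1)O[C@H](c1cc(OCc3ccccc3)c(OCc3ccccc3)c(OCc3ccccc3)c1)[C@H](OCc1ccccc1)[C@H]2c1c(OCc3ccccc3)ccc2c1O[C@H](c1cc(OCc3ccccc3)c(OCc3ccccc3)c(OCc3ccccc3)c1)[C@H](OCc1ccccc1)C2=O | intermediate
30 | (2R,3R)-3,5,7-tris(benzyloxy)-2-[3,4-bis(benzyloxy)phenyl]chroman-8-yllithium | [Li]c1c(OCc3ccccc3)cc(OCc3ccccc3)c2c1O[C@H](c1ccc(OCc3ccccc3)c(OCc3ccccc3)c1)[C@H](OCc1ccccc1)C2 | intermediate
31 | protected trimer carbinol: 29 with C4 of the middle unit bearing OH (α) and the C8 of penta-O-benzylepicatechin (β) | c1ccccc1COc1ccc2c(c1)O[C@H](c1cc(OCc3ccccc3)c(OCc3ccccc3)c(OCc3ccccc3)c1)[C@H](OCc1ccccc1)[C@H]2c1c(OCc3ccccc3)ccc2c1O[C@H](c1cc(OCc3ccccc3)c(OCc3ccccc3)c(OCc3ccccc3)c1)[C@H](OCc1ccccc1)[C@@]2(O)c1c(OCc3ccccc3)cc(OCc3ccccc3)c2c1O[C@H](c1ccc(OCc3ccccc3)c(OCc3ccccc3)c1)[C@H](OCc1ccccc1)C2 | intermediate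
32 | pentadeca-O-benzyl-epirobinetinidol-(4β→8)-epirobinetinidol-(4α→8)-epicatechin | c1ccccc1COc1ccc2c(c1)O[C@H](c1cc(OCc3ccccc3)c(OCc3ccccc3)c(OCc3ccccc3)c1)[C@H](OCc1ccccc1)[C@H]2c1c(OCc3ccccc3)ccc2c1O[C@H](c1cc(OCc3ccccc3)c(OCc3ccccc3)c(OCc3ccccc3)c1)[C@H](OCc1ccccc1)[C@@H]2c1c(OCc3ccccc3)cc(OCc3ccccc3)c2c1O[C@H](c1ccc(OCc3ccccc3)c(OCc3ccccc3)c1)[C@H](OCc1ccccc1)C2 | intermediate
33 | epirobinetinidol-(4β→8)-epirobinetinidol-(4α→8)-epicatechin (CNP0115797.2) | Oc1ccc2c(c1)O[C@H](c1cc(O)c(O)c(O)c1)[C@H](O)[C@H]2c1c(O)ccc2c1O[C@H](c1cc(O)c(O)c(O)c1)[C@H](O)[C@@H]2c1c(O)cc(O)c2c1O[C@H](c1ccc(O)c(O)c1)[C@H](O)C2 | target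

**Step count**
Total steps: 24. Longest linear sequence: 16 steps (15 → 33, steps 9–24). The terminal-unit branch (steps 1–8) joins at step 22.

**Steps most likely to fail**

Step 5 (ring expansion). The aluminium alkoxide could close onto the CH2 carbon to a spiro-epoxide, which would then open at the tertiary benzylic carbon with hydride shift or dehydrate to the benzofuran, faster than the aryl group migrates. Fallback, a Tiffeneau–Demjanov ring expansion driven by a diazonium leaving group: setting out from 9, K2CO3 in MeOH should close the spiro-epoxide F1 on purpose. NH3 in MeOH should open it at the CH2 terminus to the amino alcohol F2. NaNO2 in aqueous AcOH at 0 °C should then diazotise the primary amine and trigger the same 1,2-aryl shift, coming back to the route at ketone 11.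

Step 6 (dynamic kinetic resolution). Reduction could outrun the enolisation that racemises C2, or the catalyst could discriminate poorly between the enantiomers and the carbonyl faces, so that enantiomeric or cis/trans purity is lost. Fallback, substrate-controlled reduction and classical resolution: setting out from 11, LiBH(s-Bu)3 in THF at −78 °C should give the racemic cis alcohol by attack anti to the 2-aryl group, that is 12 together with its (2S,3S) antipode F3. Esterification with (S)-2-methoxy-2-phenylacetic acid (DCC, DMAP) should give the diastereomeric esters F4 (from 12) and F5 (from F3), to be separated by chromatography. Methanolysis of the (2R,3R) ester F4 with K2CO3 in MeOH comes back to the route at 12.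

Step 17 (DDQ oxidation of the dimer). Hydride abstraction could also take place at the doubly benzylic C4–H of the upper unit, or over-oxidation could occur, so that chemoselectivity is lost. Fallback, oxidation before the coupling with a leaving group that tolerates the coupling conditions: setting out from 18, 2,6-dimethylbenzenethiol and BF3·OEt2 at −78 °C should give the 4β-arylthio ether F6. Its C–S bond is not ionised by BF3·OEt2 at low temperature, so F6 can replace 17 as the nucleophile towards 23 under the conditions of step 16 and should give the dimer thioether F7. AgOTf in wet THF should then hydrolyse the thioether and come back to the route at 25.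

**Further compounds**
F1 | step 5 | 4,6-bis(benzyloxy)-2-[3,4-bis(benzyloxy)phenyl]-2H-spiro[1-benzofuran-3,2'-oxirane] (racemic; both diastereomers) | C1OC12C(c3ccc(OCc4ccccc4)c(OCc4ccccc4)c3)Oc3cc(OCc4ccccc4)cc(OCc4ccccc4)c32
F2 | step 5 | 3-(aminomethyl)-4,6-bis(benzyloxy)-2-[3,4-bis(benzyloxy)phenyl]-2,3-dihydro-1-benzofuran-3-ol (racemic; both diastereomers) | NCC1(O)C(c2ccc(OCc3ccccc3)c(OCc3ccccc3)c2)Oc2cc(OCc3ccccc3)cc(OCc3ccccc3)c21
F3 | step 6 | (2S,3S)-5,7-bis(benzyloxy)-2-[3,4-bis(benzyloxy)phenyl]chroman-3-ol (antipode of 12) | c1c(OCc3ccccc3)cc(OCc3ccccc3)c2c1O[C@@H](c1ccc(OCc3ccccc3)c(OCc3ccccc3)c1)[C@@H](O)C2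
F4 | step 6 | (S)-2-methoxy-2-phenylacetate of 12 | c1c(OCc3ccccc3)cc(OCc3ccccc3)c2c1O[C@H](c1ccc(OCc3ccccc3)c(OCc3ccccc3)c1)[C@H](OC(=O)[C@@H](OC)c1ccccc1)C2
F5 | step 6 | (S)-2-methoxy-2-phenylacetate of F3 | c1c(OCc3ccccc3)cc(OCc3ccccc3)c2c1O[C@@H](c1ccc(OCc3ccccc3)c(OCc3ccccc3)c1)[C@@H](OC(=O)[C@@H](OC)c1ccccc1)C2
F6 | step 17 | (2R,3S)-3,5,7-tris(benzyloxy)-4β-[(2,6-dimethylphenyl)sulfanyl]-2-[3,4,5-tris(benzyloxy)phenyl]chroman | c1ccccc1COc1cc(OCc2ccccc2)c2c(c1)O[C@H](c1cc(OCc3ccccc3)c(OCc3ccccc3)c(OCc3ccccc3)c1)[C@H](OCc1ccccc1)[C@H]2Sc1c(C)cccc1C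
F7 | step 17 | 24 with a 4β-[(2,6-dimethylphenyl)sulfanyl] group on the lower unit | c1ccccc1COc1ccc2c(c1)O[C@H](c1cc(OCc3ccccc3)c(OCc3ccccc3)c(OCc3ccccc3)c1)[C@H](OCc1ccccc1)[C@H]2c1c(OCc3ccccc3)cc(OCc3ccccc3)c2c1O[C@H](c1cc(OCc3ccccc3)c(OCc3ccccc3)c(OCc3ccccc3)c1)[C@H](OCc1ccccc1)[C@H]2Sc1c(C)cccc1C
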